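**Plan**

- Retrosynthesis: the acid, the acetyl group and one indole N–H are masked as methyl ester, dimethyl ketal and N-tosyl (tosyl = 4-methylbenzenesulfonyl). The pyrrole is then cut in one operation at N1–C2, N1–C5 and at the bond from pyrrole C4 to C3 of its indole. The resulting enedione is cut at its C3=C4 alkene into an arylpyruvate and a ketoaldehyde.
- Enabling feature: pyrrole C4 lies β (through C3) to the carbonyl carbon that becomes C2, and C3 of an indole is its natural nucleophilic site, so the C4 indole can enter as plain indole. C2 and C5 are both ketone carbons in a 1,4 relation, ready to take up N1.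
- Forward: indole-3-carbaldehyde is N-tosylated, olefinated and hydrolysed to the arylpyruvate (steps 1–3). 3,3-Dimethoxybutan-2-one is oxidized to the ketoaldehyde (step 4). A Knoevenagel condensation joins the two chains (step 5).
- The pyrrole, the only ring made in the route, is closed in step 6 by indole addition and ammonia condensation. Ketal hydrolysis (step 7) and KOH (step 8) finish the synthesis.
- Stereochemistry: the target has no stereocentre. The alkene geometry of the enedione and the two transient sp3 centres of the diketone are erased when the pyrrole aromatizes.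

Key step: step 6

Remark on the chemistry: compound 6 is drawn as the keto tautomer although its enol should predominate. Compound 9 is drawn as the E isomer, but either alkene isomer serves in step 6.

**Route**

Step 1
Reactants: 1 1H-indole-3-carbaldehyde
Product: 2 1-tosyl-1H-indole-3-carbaldehyde
Conditions: NaH, THF, 0 °C; then TsCl, 0 °C → rt
Reagents that add atoms: 4-methylbenzenesulfonyl chloride, Cc1ccc(cc1)S(=O)(=O)Cl
Why: N-sulfonylation of the sodium indolide is a standard protection, and the sulfonyl group lowers the donor power of this indole, which matters for the regiochemistry of step 6.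

Step 2
Reactants: 2 1-tosyl-1H-indole-3-carbaldehyde; 3 methyl 2-[(tert-butoxycarbonyl)amino]-2-(dimethoxyphosphoryl)acetate
Product: 4 methyl (Z)-2-[(tert-butoxycarbonyl)amino]-3-(1-tosyl-1H-indol-3-yl)prop-2-enoate
Conditions: DBU, CH2Cl2, 0 °C → rt
Reagents that add atoms: none
Why: Horner–Wadsworth–Emmons olefination of aromatic aldehydes with the phosphonoglycinate under amidine base should give the Z-dehydroamino ester, whose geometry is irrelevant to the next step.

Step 3
Reactants: 4 methyl (Z)-2-[(tert-butoxycarbonyl)amino]-3-(1-tosyl-1H-indol-3-yl)prop-2-enoate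
Product: 6 methyl 2-oxo-3-(1-tosyl-1H-indol-3-yl)propanoate, via methyl (Z)-2-amino-3-(1-tosyl-1H-indol-3-yl)prop-2-enoate 5 (not isolated)
Conditions: TFA, CH2Cl2, 0 °C → rt; then H2O, THF, rt
Reagents that add atoms: water, O
Why: Acidolytic Boc cleavage frees the primary enamine, which tautomerizes to the α-imino ester and is hydrolysed by water to the α-keto ester (enecarbamate hydrolysis), while the methyl ester and the N-sulfonyl group tolerate the acid.

Step 4
Reactants: 7 3,3-dimethoxybutan-2-one
Product: 8 3,3-dimethoxy-2-oxobutanal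
Conditions: SeO2, 1,4-dioxane, H2O (2 equiv), 80 °C
Reagents that add atoms: selenium dioxide, O=[Se]=O
Why: Riley oxidation converts the only enolizable position, the methyl group next to the ketone, into the aldehyde, and the adjacent carbonyl disfavours oxocarbenium formation so the ketal should hold in the weakly acidic medium.

Step 5
Reactants: 6 methyl 2-oxo-3-(1-tosyl-1H-indol-3-yl)propanoate; 8 3,3-dimethoxy-2-oxobutanal
Product: 9 methyl (E)-6,6-dimethoxy-2,5-dioxo-3-(1-tosyl-1H-indol-3-yl)hept-3-enoate
Conditions: piperidine (20 mol %), AcOH (20 mol %), 4 Å MS, toluene, rt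
Reagents that add atoms: none
Why: Knoevenagel condensation in which the doubly activated C3 methylene of the pyruvate adds to the iminium ion of the non-enolizable, highly electrophilic aldehyde and the Mannich adduct loses piperidine by E1cB elimination, a path that never passes through a free β-hydroxy ester able to lactonize.

Step 6
Reactants: 9 methyl (E)-6,6-dimethoxy-2,5-dioxo-3-(1-tosyl-1H-indol-3-yl)hept-3-enoate; 10 1H-indole
Product: 12 methyl 5-(1,1-dimethoxyethyl)-4-(1H-indol-3-yl)-3-(1-tosyl-1H-indol-3-yl)-1H-pyrrole-2-carboxylate, via methyl 4-(1H-indol-3-yl)-6,6-dimethoxy-2,5-dioxo-3-(1-tosyl-1H-indol-3-yl)heptanoate 11 (not isolated)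
Conditions: Sc(OTf)3 (10 mol %), MeCN, 0 °C → rt; then NH4OAc, MeOH, 60 °C
Reagents that add atoms: ammonium acetate, CC(=O)[O-].[NH4+]
Why: Sc(OTf)3 chelates the 1,2-dicarbonyl unit of the ketoester and activates the C2=O/C3=C4 enone, so indole attacks through its C3 at the unsubstituted C4 and rearomatizes by proton loss to give diketone 11, a Friedel–Crafts Michael addition of the kind established for β,γ-unsaturated α-ketoesters and 2-ene-1,4-diones. Ammonia from NH4OAc then condenses with the ketoester carbonyl, the nitrogen closes onto the C5 ketone by 5-exo-trig addition, and loss of two molecules of water aromatizes the ring, which is a Paal–Knorr pyrrole synthesis forming N1–C2 and N1–C5. The two stereocentres created at C3 and C4 of 11 are transient and disappear on aromatization, so none needs control. The step requires 1,4-addition at C4 in preference to attack at C3 or at the ketone carbonyl; C3 is fully substituted and carries the bulky sulfonylindole, whose tosyl group suppresses azafulvenium-type activation of C3, while chelation singles out the enone whose β-carbon is C4. The ketal should resist the Lewis acid because ionization beside the C5 carbonyl is disfavoured, it leaves only the C2/C5 carbonyl pair open to ammonia, and methanol as co-solvent makes any ketal or ester exchange degenerate.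

Step 7
Reactants: 12 methyl 5-(1,1-dimethoxyethyl)-4-(1H-indol-3-yl)-3-(1-tosyl-1H-indol-3-yl)-1H-pyrrole-2-carboxylate
Product: 13 methyl 5-acetyl-4-(1H-indol-3-yl)-3-(1-tosyl-1H-indol-3-yl)-1H-pyrrole-2-carboxylate
Conditions: 1 M HCl, THF, rt
Reagents that add atoms: water, O
Why: Acid-catalysed ketal hydrolysis should be fast because the pyrrole ring stabilizes the oxocarbenium ion, and the ester and sulfonamide are inert to dilute acid at room temperature.

Step 8
Reactants: 13 methyl 5-acetyl-4-(1H-indol-3-yl)-3-(1-tosyl-1H-indol-3-yl)-1H-pyrrole-2-carboxylate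
Product: 14 5-acetyl-3,4-di(1H-indol-3-yl)-1H-pyrrole-2-carboxylic acid
Conditions: KOH, MeOH/THF/H2O, 65 °C; then 1 M HCl to pH 3, 0 °C
Reagents that add atoms: potassium hydroxide, [K+].[OH-]
Why: Hot methanolic KOH effects ester saponification and nucleophilic N-desulfonylation of the indole in one operation, while the acetylpyrrole is held as its unreactive anion until the cold acidification.

**Compound list**

1 | 1H-indole-3-carbaldehyde | O=Cc1c[nH]c2ccccc12 | starting material
2 | 1-tosyl-1H-indole-3-carbaldehyde | O=Cc1cn(S(=O)(=O)c2ccc(C)cc2)c2ccccc12 | intermediate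
3 | methyl 2-[(tert-butoxycarbonyl)amino]-2-(dimethoxyphosphoryl)acetate (racemic) | COC(=O)C(NC(=O)OC(C)(C)C)P(=O)(OC)OC | starting material
4 | methyl (Z)-2-[(tert-butoxycarbonyl)amino]-3-(1-tosyl-1H-indol-3-yl)prop-2-enoate | COC(=O)/C(NC(=O)OC(C)(C)C)=C/c1cn(S(=O)(=O)c2ccc(C)cc2)c2ccccc12 | intermediate
5 | methyl (Z)-2-amino-3-(1-tosyl-1H-indol-3-yl)prop-2-enoate (formed in the flask as its trifluoroacetate, not isolated) | COC(=O)/C(N)=C/c1cn(S(=O)(=O)c2ccc(C)cc2)c2ccccc12 | intermediate
6 | methyl 2-oxo-3-(1-tosyl-1H-indol-3-yl)propanoate | COC(=O)C(=O)Cc1cn(S(=O)(=O)c2ccc(C)cc2)c2ccccc12 | intermediate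
7 | 3,3-dimethoxybutan-2-one | CC(=O)C(C)(OC)OC | starting material
8 | 3,3-dimethoxy-2-oxobutanal | CC(OC)(OC)C(=O)C=O | intermediate
9 | methyl (E)-6,6-dimethoxy-2,5-dioxo-3-(1-tosyl-1H-indol-3-yl)hept-3-enoate | COC(=O)C(=O)/C(c1cn(S(=O)(=O)c2ccc(C)cc2)c2ccccc12)=C/C(=O)C(C)(OC)OC | intermediate
10 | 1H-indole | c1ccc2[nH]ccc2c1 | starting material
11 | methyl 4-(1H-indol-3-yl)-6,6-dimethoxy-2,5-dioxo-3-(1-tosyl-1H-indol-3-yl)heptanoate (mixture of diastereomers, formed in the flask, not isolated) | COC(=O)C(=O)C(c1cn(S(=O)(=O)c2ccc(C)cc2)c2ccccc12)C(c1c[nH]c2ccccc12)C(=O)C(C)(OC)OC | intermediate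
12 | methyl 5-(1,1-dimethoxyethyl)-4-(1H-indol-3-yl)-3-(1-tosyl-1H-indol-3-yl)-1H-pyrrole-2-carboxylate | COC(=O)c1[nH]c(C(C)(OC)OC)c(-c2c[nH]c3ccccc23)c1-c1cn(S(=O)(=O)c2ccc(C)cc2)c2ccccc12 | intermediate
13 | methyl 5-acetyl-4-(1H-indol-3-yl)-3-(1-tosyl-1H-indol-3-yl)-1H-pyrrole-2-carboxylate | COC(=O)c1[nH]c(C(C)=O)c(-c2c[nH]c3ccccc23)c1-c1cn(S(=O)(=O)c2ccc(C)cc2)c2ccccc12 | intermediate
14 | 5-acetyl-3,4-di(1H-indol-3-yl)-1H-pyrrole-2-carboxylic acid | CC(=O)c1[nH]c(C(=O)O)c(-c2c[nH]c3ccccc23)c1-c1c[nH]c2ccccc12 | target

**Step count**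

Total: 8 steps. Longest linear sequence: 7 steps (1, 2, 3, 5, 6, 7, 8 from indole-3-carbaldehyde); step 4 is a one-step side branch.

**Steps most likely to fail**

Step 6. Indole may add in the 1,2 sense to the ketoester carbonyl, the enolized diketone may close to a furan on the Lewis acid before ammonia is introduced, or the ketal may ionize once the electron-rich pyrrole has formed. The fallback makes the C4–indole bond by cross-coupling instead of conjugate addition. It sets out from 9 and returns at 13.
- The alkene of 9 is reduced with Zn dust in AcOH at 0 °C to the saturated diketone methyl 6,6-dimethoxy-2,5-dioxo-3-(1-tosyl-1H-indol-3-yl)heptanoate F1.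
- Paal–Knorr condensation with NH4OAc in MeOH at 60 °C gives methyl 5-(1,1-dimethoxyethyl)-3-(1-tosyl-1H-indol-3-yl)-1H-pyrrole-2-carboxylate F2.
- NBS with pyridine in THF at −78 °C brominates the only free ring position to methyl 4-bromo-5-(1,1-dimethoxyethyl)-3-(1-tosyl-1H-indol-3-yl)-1H-pyrrole-2-carboxylate F3.
- Suzuki–Miyaura coupling with commercial 1-Boc-indole-3-boronic acid pinacol ester (Pd(OAc)2, SPhos, K3PO4, toluene/H2O, 90 °C) gives tert-butyl 3-[2-(1,1-dimethoxyethyl)-5-(methoxycarbonyl)-4-(1-tosyl-1H-indol-3-yl)-1H-pyrrol-3-yl]-1H-indole-1-carboxylate F4.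
- TFA in wet CH2Cl2 removes the Boc group and the ketal together and delivers 13.

Step 5. The aldol-type intermediate may lactonize onto the methyl ester, the pyruvate may self-condense, or a second pyruvate may add to the product enedione. The fallback builds the C3–C4 bond by alkylation and introduces the alkene by oxidation. It sets out from 6 (with 7 as the source of the electrophile) and returns at 9.
- 7 is brominated at its methyl group with Br2 in MeOH at 0 °C, where ketal exchange is degenerate, to give 1-bromo-3,3-dimethoxybutan-2-one F5.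
- C-alkylation of the enolate of 6 with this bromide (K2CO3, acetone, rt) gives the saturated diketone methyl 6,6-dimethoxy-2,5-dioxo-3-(1-tosyl-1H-indol-3-yl)heptanoate F1, the same compound as in the fallback above.
- Selenenylation at the enolized C3 with PhSeCl and pyridine in CH2Cl2 gives methyl 6,6-dimethoxy-2,5-dioxo-3-(phenylselanyl)-3-(1-tosyl-1H-indol-3-yl)heptanoate F6.
- Oxidation with H2O2 at 0 °C triggers syn elimination of the selenoxide toward C4, the only carbon carrying β-hydrogens, and gives 9.

Step 4. The ketal may be cleaved in hot aqueous selenous acid, the aldehyde may be over-oxidized to the keto acid, and the product may be held back as hydrate on colloidal selenium. The fallback reaches the ketoaldehyde by oxidative cleavage of an enaminone. It sets out from 7 and returns at 8.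
- Condensation of 7 with N,N-dimethylformamide dimethyl acetal (neat, 100 °C) gives (E)-1-(dimethylamino)-4,4-dimethoxypent-1-en-3-one F7.
- Sensitized photooxygenation (O2, tetraphenylporphyrin, hν, CH2Cl2, −20 °C) cleaves the enamine double bond through a dioxetane under neutral conditions and gives 8.

**Further compounds**

F1 | step 6 | methyl 6,6-dimethoxy-2,5-dioxo-3-(1-tosyl-1H-indol-3-yl)heptanoate (racemic) | COC(=O)C(=O)C(CC(=O)C(C)(OC)OC)c1cn(S(=O)(=O)c2ccc(C)cc2)c2ccccc12
F2 | step 6 | methyl 5-(1,1-dimethoxyethyl)-3-(1-tosyl-1H-indol-3-yl)-1H-pyrrole-2-carboxylate | COC(=O)c1[nH]c(C(C)(OC)OC)cc1-c1cn(S(=O)(=O)c2ccc(C)cc2)c2ccccc12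
F3 | step 6 | methyl 4-bromo-5-(1,1-dimethoxyethyl)-3-(1-tosyl-1H-indol-3-yl)-1H-pyrrole-2-carboxylate | COC(=O)c1[nH]c(C(C)(OC)OC)c(Br)c1-c1cn(S(=O)(=O)c2ccc(C)cc2)c2ccccc12
F4 | step 6 | tert-butyl 3-[2-(1,1-dimethoxyethyl)-5-(methoxycarbonyl)-4-(1-tosyl-1H-indol-3-yl)-1H-pyrrol-3-yl]-1H-indole-1-carboxylate | COC(=O)c1[nH]c(C(C)(OC)OC)c(-c2cn(C(=O)OC(C)(C)C)c3ccccc23)c1-c1cn(S(=O)(=O)c2ccc(C)cc2)c2ccccc12
F5 | step 5 | 1-bromo-3,3-dimethoxybutan-2-one | CC(OC)(OC)C(=O)CBr
F6 | step 5 | methyl 6,6-dimethoxy-2,5-dioxo-3-(phenylselanyl)-3-(1-tosyl-1H-indol-3-yl)heptanoate (racemic) | COC(=O)C(=O)C([Se]c1ccccc1)(CC(=O)C(C)(OC)OC)c1cn(S(=O)(=O)c2ccc(C)cc2)c2ccccc12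
F7 | step 4 | (E)-1-(dimethylamino)-4,4-dimethoxypent-1-en-3-one | CN(C)/C=C/C(=O)C(C)(OC)OC
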